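Cuts (ring atoms: O1, O2, C3 = peroxyketal carbon, C4, C5, C6 = CH): the alkyne C(sp)–vinyl C(sp2) bond; O1–C6 of the 1,2-dioxane; C3–O2 and C3–OMe (back to C=CH2); the C–C/C–O pair of a β-lactone (aldehyde + ketene); C4–C5 (Claisen).
Enabling feature: O1 on C6 lies β to the ester carbonyl. The array O1–C6–CH2–C(=O) therefore matches, atom for atom, O1–C4–C3–C2 of a 4-alkyloxetan-2-one, whose strained alkyl C–O bond can be displaced by a peroxide oxygen held on the C3–C4–C5 tether.
Forward order: alkynol → 2-substituted allyl alcohol → Claisen aldehyde → β-lactone (temporary four-membered ring) → methoxy hydroperoxide → dioxane closes as the oxetanone opens → ester formation and C3 adjustment → dienyne chain joined last by Sonogashira coupling.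
Stereochemistry: C6 comes from the alkaloid-catalysed ketene–aldehyde cycloaddition (R lactone) and is passed on with inversion (6S). C3 is set by equilibration in acidic methanol to the chair with axial OMe and both carbon chains equatorial (3R, OMe cis to the C6 arm). The E-alkene comes from the Takai olefination and is retained in the coupling.

Key step: step 8

Assumption: O-trimethylsilylquinidine is taken as the pseudoenantiomer that gives the (R)-lactone from an unbranched aldehyde; if the sense of induction is the opposite, O-trimethylsilylquinine replaces it and nothing else changes.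

Step 1
Reactants: 1 hept-6-yn-1-ol
Product: 2 hept-6-ynal
Conditions: TEMPO (5 mol%), PhI(OAc)2, CH2Cl2, rt
Reagents that add atoms: none
Why: The oxoammonium (TEMPO/PhI(OAc)2) oxidation of a primary alcohol stops at the aldehyde under neutral, metal-free conditions that leave a terminal alkyne untouched.

Step 2
Reactants: 2 hept-6-ynal
Product: 3 2-methylidenehept-6-ynal
Conditions: 37% aq. HCHO, pyrrolidine (10 mol%), EtCO2H (10 mol%), i-PrOH, 45 °C
Reagents that add atoms: formaldehyde, C=O
Why: The amine/acid-catalysed α-methylenation (Mannich condensation with formaldehyde followed by loss of the amine) is general for unbranched aldehydes, stops after one CH2 transfer because the enal has no α-hydrogen left, and does not affect the alkyne.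

Step 3
Reactants: 3 2-methylidenehept-6-ynal
Product: 4 2-methylidenehept-6-yn-1-ol
Conditions: NaBH4, CeCl3·7H2O, MeOH, 0 °C
Reagents that add atoms: none
Why: The Luche reduction delivers hydride 1,2 to the enal carbonyl, so the 1,1-disubstituted alkene is kept and the allylic alcohol needed for the rearrangement is obtained.

Step 4
Reactants: 4 2-methylidenehept-6-yn-1-ol; 5 ethyl vinyl ether
Product: 6 2-[(ethenyloxy)methyl]hept-1-en-6-yne (the vinyl ether of 4)
Conditions: Pd(OAc)2 (5 mol%), 1,10-phenanthroline (5 mol%), 5 as solvent (large excess), rt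
Reagents that add atoms: none
Why: Pd(II)/phenanthroline-catalysed transfer vinylation (vinyl ether exchange) works best on unhindered primary alcohols, is pulled forward by the large excess of 5, and avoids mercury(II) salts that could mercurate or hydrate the terminal alkyne.

Step 5
Reactants: 6 2-[(ethenyloxy)methyl]hept-1-en-6-yne
Product: 7 4-methylidenenon-8-ynal
Conditions: PhMe, sealed tube, 150 °C
Reagents that add atoms: none
Why: The thermal Claisen [3,3]-sigmatropic rearrangement of an allyl vinyl ether is driven by C=O formation, turns the oxygen-bearing CH2 into the new exocyclic methylene while adding the two-carbon aldehyde arm, creates no stereocentre, and leaves the isolated alkyne inert at this temperature.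

Step 6
Reactants: 7 4-methylidenenon-8-ynal; 8 acetyl chloride
Product: 10 (4R)-4-(3-methylideneoct-7-yn-1-yl)oxetan-2-one, via ketene 9 (not isolated)
Conditions: O-TMS-quinidine (10 mol%), LiClO4 (30 mol%), i-Pr2NEt, CH2Cl2/Et2O, −78 °C, slow addition of 8
Reagents that add atoms: none
Why: In this catalytic asymmetric acyl halide–aldehyde cyclocondensation (formal ketene–aldehyde [2+2] cycloaddition) the amine base turns 8 into ketene 9, the silylated alkaloid converts 9 into a chiral ammonium enolate that adds to one face of the lithium-activated unbranched aldehyde and then lactonises, so the new stereocentre C4 of the lactone is set as R by the catalyst alone.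

Step 7
Reactants: 10 (4R)-4-(3-methylideneoct-7-yn-1-yl)oxetan-2-one
Product: 12 (4R)-4-(3-hydroperoxy-3-methoxyoct-7-yn-1-yl)oxetan-2-one (both epimers at the ketal carbon), via carbonyl oxide 11 (not isolated)
Conditions: O3 (1 equiv, Sudan Red 7B end point), CH2Cl2/MeOH, −78 °C; N2 purge, no reductive work-up, concentration below 20 °C
Reagents that add atoms: ozone, [O-][O+]=O; methanol, CO
Why: Ozonolysis in a participating solvent (Criegee mechanism) is chemoselective because the electron-rich 1,1-disubstituted alkene consumes ozone far faster than a terminal alkyne, the cycloreversion places the carbonyl oxide on the more substituted carbon (11, with formaldehyde as partner), methanol traps 11 as the α-methoxy hydroperoxide without facial bias so that the new ketal centre is deliberately left as an epimer mixture, and neutral methanol at −78 °C does not open the β-lactone.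

Step 8
Reactants: 12 (4R)-4-(3-hydroperoxy-3-methoxyoct-7-yn-1-yl)oxetan-2-one (both ketal epimers)
Product: 15 2-[(6S)-3-methoxy-3-(pent-4-yn-1-yl)-1,2-dioxan-6-yl]acetic acid (both C3 epimers), via caesium alkylperoxide 13 (not isolated), via caesium carboxylate 14 (not isolated)
Conditions: Cs2CO3 (1.1 equiv), 4 Å MS, DMF (0.02 M), 0 °C → rt; then cold 0.5 M HCl to pH 3–4
Reagents that add atoms: none
Why: Proposed new method: Cs2CO3 removes only the hydroperoxide proton (far more acidic than the lactone α-CH2), and the α-effect peroxy anion 13 attacks C4 of the oxetan-2-one anti to its C4–O1 bond, so that the O1–C6 bond of the dioxane forms while the four-membered ring opens and its strain is released into carboxylate 14. The closest known reaction types are the alkyl–oxygen SN2 opening of 4-alkyl β-lactones by soft nucleophiles (azide, thiolates, sulfonamide anions, cuprates) with inversion and the base-induced cyclisation of hydroperoxy ketals onto secondary sulfonates, but a peroxide nucleophile has not been used on a β-lactone. The 1,2-dioxane closes in the 6-exo-tet mode, the departing oxygen lying outside the new ring. C6 is the only stereocentre affected and is fixed by the substrate, since backside displacement turns the R-configured lactone carbon into the S-configured peroxy carbon, whereas C3 stays an epimer mixture that step 9 corrects. The step needs alkyl over acyl attack and substitution over elimination: the C3–C4–C5 tether allows a six-membered transition state at the alkyl carbon but would demand an eight-membered cyclic perester at the carbonyl, dilution holds back intermolecular acylation, and the ring C–O bond of a β-lactone is nearly orthogonal to the π system of its enolate, which disfavours E1cB loss of the stereocentre. The product leaves the reaction as a carboxylate that carbonate cannot enolise, so it cannot reopen by retro-Michael cleavage.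

Step 9
Reactants: 15 2-[(6S)-3-methoxy-3-(pent-4-yn-1-yl)-1,2-dioxan-6-yl]acetic acid (both C3 epimers)
Product: 18 methyl 2-[(3R,6S)-3-methoxy-3-(pent-4-yn-1-yl)-1,2-dioxan-6-yl]acetate, via C3-epimeric methyl esters 16 (not isolated), via peroxycarbenium ion 17 (not isolated)
Conditions: p-TsOH·H2O (15 mol%), MeOH, rt
Reagents that add atoms: methanol, CO
Why: Fischer esterification and acid-catalysed peroxyketal exchange run side by side in acidic methanol: the esters 16 lose and regain methanol reversibly through the peroxycarbenium ion 17, which drains the mixture into the most stable chair with OMe axial (anomeric stabilisation by O2) and both carbon chains equatorial, that is OMe cis to the C6 arm and C3 = R, while C6 is safe because its C–O bond is never broken.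

Step 10
Reactants: 19 dec-9-en-1-ol
Product: 20 dec-9-enal
Conditions: TEMPO (5 mol%), PhI(OAc)2, CH2Cl2, rt
Reagents that add atoms: none
Why: The same oxoammonium oxidation as in step 1 stops at the aldehyde and does not touch the terminal alkene.

Step 11
Reactants: 20 dec-9-enal
Product: 21 (1E)-1-iodoundeca-1,10-diene
Conditions: CrCl2 (6 equiv), CHI3 (2 equiv), 1,4-dioxane/THF (6:1), 0 °C → rt
Reagents that add atoms: iodoform, IC(I)I
Why: The Takai olefination adds the gem-dichromium species formed from CHI3 and CrCl2 to the aldehyde and eliminates preferentially to the E-vinyl iodide, the dioxane-rich solvent raises the E preference for unbranched aldehydes, and Cr(II) ignores the isolated terminal alkene.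

Step 12
Reactants: 18 methyl 2-[(3R,6S)-3-methoxy-3-(pent-4-yn-1-yl)-1,2-dioxan-6-yl]acetate; 21 (1E)-1-iodoundeca-1,10-diene
Product: 22 methyl 2-[(3R,6S)-3-[(6E)-hexadeca-6,15-dien-4-yn-1-yl]-3-methoxy-1,2-dioxan-6-yl]acetate
Conditions: PdCl2(PPh3)2 (5 mol%), CuI (10 mol%), Et3N, THF, rt, degassed
Reagents that add atoms: none
Why: The Sonogashira coupling joins the terminal alkyne to the vinyl iodide at room temperature with retention of the E geometry, Pd/Cu cross-couplings are tolerated by dialkyl peroxides and peroxyketals of the 1,2-dioxane type, the low phosphine load limits O–O reduction, and a tertiary amine in THF is too weak a base to enolise the ester and reopen the ring at C6.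

Compound list
1 | hept-6-yn-1-ol | C#CCCCCCO | starting material
2 | hept-6-ynal | C#CCCCCC=O | intermediate
3 | 2-methylidenehept-6-ynal | C=C(C=O)CCCC#C | intermediate
4 | 2-methylidenehept-6-yn-1-ol | C=C(CO)CCCC#C | intermediate
5 | ethyl vinyl ether | C=COCC | starting material
6 | 2-[(ethenyloxy)methyl]hept-1-en-6-yne | C=COCC(=C)CCCC#C | intermediate
7 | 4-methylidenenon-8-ynal | C=C(CCC=O)CCCC#C | intermediate
8 | acetyl chloride | CC(=O)Cl | starting material
9 | ketene (not isolated) | C=C=O | intermediate
10 | (4R)-4-(3-methylideneoct-7-yn-1-yl)oxetan-2-one | C=C(CC[C@@H]1CC(=O)O1)CCCC#C | intermediate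
11 | carbonyl oxide of the (4R)-lactone ketone (not isolated) | C#CCCCC(=[O+][O-])CC[C@@H]1CC(=O)O1 | intermediate
12 | (4R)-4-(3-hydroperoxy-3-methoxyoct-7-yn-1-yl)oxetan-2-one, both ketal epimers | C#CCCCC(OC)(OO)CC[C@@H]1CC(=O)O1 | intermediate
13 | caesium alkylperoxide of 12 (not isolated) | C#CCCCC(OC)(O[O-])CC[C@@H]1CC(=O)O1.[Cs+] | intermediate
14 | caesium 2-[(6S)-3-methoxy-3-(pent-4-yn-1-yl)-1,2-dioxan-6-yl]acetate, both C3 epimers (not isolated) | C#CCCCC1(OC)CC[C@@H](CC(=O)[O-])OO1.[Cs+] | intermediate
15 | 2-[(6S)-3-methoxy-3-(pent-4-yn-1-yl)-1,2-dioxan-6-yl]acetic acid, both C3 epimers | C#CCCCC1(OC)CC[C@@H](CC(=O)O)OO1 | intermediate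
16 | methyl 2-[(6S)-3-methoxy-3-(pent-4-yn-1-yl)-1,2-dioxan-6-yl]acetate, both C3 epimers (not isolated) | C#CCCCC1(OC)CC[C@@H](CC(=O)OC)OO1 | intermediate
17 | (6S)-peroxycarbenium ion formed by loss of methanol from 16 (not isolated) | C#CCCCC1=[O+]O[C@H](CC(=O)OC)CC1 | intermediate
18 | methyl 2-[(3R,6S)-3-methoxy-3-(pent-4-yn-1-yl)-1,2-dioxan-6-yl]acetate | C#CCCC[C@]1(OC)CC[C@@H](CC(=O)OC)OO1 | intermediate
19 | dec-9-en-1-ol | C=CCCCCCCCCO | starting material
20 | dec-9-enal | C=CCCCCCCCC=O | intermediate
21 | (1E)-1-iodoundeca-1,10-diene | C=CCCCCCCC/C=C/I | intermediate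
22 | methyl 2-[(3R,6S)-3-[(6E)-hexadeca-6,15-dien-4-yn-1-yl]-3-methoxy-1,2-dioxan-6-yl]acetate | C=CCCCCCCC/C=C/C#CCCC[C@]1(OC)CC[C@@H](CC(=O)OC)OO1 | target

Total step count: 12. Longest linear sequence: 10 steps (steps 1–9 and 12); steps 10 and 11 form the side branch.

Steps most likely to fail

1. Step 8 (the new method).
- What may go wrong: the peroxy anion may attack a lactone carbonyl of another molecule (perester formation and oligomerisation). Base may cause elimination across the former lactone carbons. The secondary carbon may simply resist displacement.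
- Fallback: known chemistry only, setting out from 10 and coming back at 15.
- The lactone is reduced with LiAlH4 (THF, 0 °C) to (3R)-6-methylideneundec-10-yne-1,3-diol F1. The primary hydroxyl is silylated selectively (TBSCl, imidazole, CH2Cl2, 0 °C) to give (3R)-1-[(tert-butyldimethylsilyl)oxy]-6-methylideneundec-10-yn-3-ol F2.
- MsCl/Et3N then converts the secondary hydroxyl into (3R)-1-[(tert-butyldimethylsilyl)oxy]-6-methylideneundec-10-yn-3-yl methanesulfonate F3. With the carbonyl gone, this sulfonate no longer has an acidified neighbouring C–H and cannot leave by E1cB.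
- Ozonolysis in CH2Cl2/MeOH at −78 °C gives (3R)-1-[(tert-butyldimethylsilyl)oxy]-6-hydroperoxy-6-methoxyundec-10-yn-3-yl methanesulfonate F4.
- KOtBu/18-crown-6 in THF closes F4 by the established 6-exo-tet displacement of a secondary sulfonate with inversion. This gives (6S)-6-{2-[(tert-butyldimethylsilyl)oxy]ethyl}-3-methoxy-3-(pent-4-yn-1-yl)-1,2-dioxane F5.
- Buffered HF·pyridine frees 2-[(6S)-3-methoxy-3-(pent-4-yn-1-yl)-1,2-dioxan-6-yl]ethanol F6. TEMPO/PhI(OAc)2 in aqueous MeCN oxidises F6 to acid 15.

2. Step 9.
- What may go wrong: the bias at equilibrium may be incomplete. The ring may drift open to the acyclic dimethyl ketal hydroperoxide. The long exposure that the esterification needs may cause acid-induced O–O heterolysis.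
- Fallback: it sets out from 15 and comes back at 18, and it replaces the protic thermodynamic funnel by separation plus kinetic trapping.
- The acid is esterified under neutral conditions (TMSCHN2, PhMe/MeOH, 0 °C) and the ester mixture 16 is now isolated. Chromatography divides it into 18 and its epimer methyl 2-[(3S,6S)-3-methoxy-3-(pent-4-yn-1-yl)-1,2-dioxan-6-yl]acetate F7.
- F7 alone is ionised under aprotic conditions (cat. TMSOTf, MeOSiMe3, CH2Cl2, −78 °C). The methoxy group then adds axially to the half-chair cation under stereoelectronic control, which gives 18.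

3. Step 12.
- What may go wrong: Pd(0), phosphine or Cu(I) may reduce the O–O bond. Copper may promote homocoupling of the alkyne. The amine may trigger retro-Michael opening and reclosure that erodes C6.
- Fallback: it sets out from 18 and comes back at 22, and it changes the coupling to an amine-, copper- and phosphine-free Stille reaction.
- The terminal alkyne is stannylated under neutral conditions (Bu3SnOMe, cat. ZnBr2, THF, rt) to methyl 2-[(3R,6S)-3-methoxy-3-[5-(tributylstannyl)pent-4-yn-1-yl]-1,2-dioxan-6-yl]acetate F8.
- F8 is coupled with 21 (Pd2(dba)3, AsPh3, DMF, rt) with retention of the E geometry to give 22.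

Further compounds
F1 | step 8 | (3R)-6-methylideneundec-10-yne-1,3-diol | C=C(CC[C@@H](O)CCO)CCCC#C
F2 | step 8 | (3R)-1-[(tert-butyldimethylsilyl)oxy]-6-methylideneundec-10-yn-3-ol | C=C(CC[C@@H](O)CCO[Si](C)(C)C(C)(C)C)CCCC#C
F3 | step 8 | (3R)-1-[(tert-butyldimethylsilyl)oxy]-6-methylideneundec-10-yn-3-yl methanesulfonate | C=C(CC[C@@H](OS(C)(=O)=O)CCO[Si](C)(C)C(C)(C)C)CCCC#C
F4 | step 8 | (3R)-1-[(tert-butyldimethylsilyl)oxy]-6-hydroperoxy-6-methoxyundec-10-yn-3-yl methanesulfonate, both ketal epimers | C#CCCCC(OC)(OO)CC[C@@H](OS(C)(=O)=O)CCO[Si](C)(C)C(C)(C)C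
F5 | step 8 | (6S)-6-{2-[(tert-butyldimethylsilyl)oxy]ethyl}-3-methoxy-3-(pent-4-yn-1-yl)-1,2-dioxane, both C3 epimers | C#CCCCC1(OC)CC[C@@H](CCO[Si](C)(C)C(C)(C)C)OO1
F6 | step 8 | 2-[(6S)-3-methoxy-3-(pent-4-yn-1-yl)-1,2-dioxan-6-yl]ethanol, both C3 epimers | C#CCCCC1(OC)CC[C@@H](CCO)OO1
F7 | step 9 | methyl 2-[(3S,6S)-3-methoxy-3-(pent-4-yn-1-yl)-1,2-dioxan-6-yl]acetate | C#CCCC[C@@]1(OC)CC[C@@H](CC(=O)OC)OO1
F8 | step 12 | methyl 2-[(3R,6S)-3-methoxy-3-[5-(tributylstannyl)pent-4-yn-1-yl]-1,2-dioxan-6-yl]acetate | CCCC[Sn](CCCC)(CCCC)C#CCCC[C@]1(OC)CC[C@@H](CC(=O)OC)OO1
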